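Ring B (C5–C10, labdane numbering) is read as a squarate plus an alkene. C6(O)–C7(O)–C8(CH3)–C9 are the four carbons of a 4-hydroxycyclobutenone. C5=C10 is the tetrasubstituted double bond of a 2,6,6-trimethylcyclohexenyl group (ring A) on its carbinol carbon. Heating opens the four-membered ring to a dienylketene, which closes onto C10. This one operation gives ring B, the C9–C10 bond, quaternary C10 and an enedione with both oxygens and the C8 methyl in place. A menthyl enol ether at C7 makes the C10 epimers separable and leaves when the side chain enters at C9. Hydride and acetate, both from the α face, then set C6 and C7.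

Key step: step 6

Remark: labdane numbering and α/β descriptors (10-CH3 = β) are used for all bicyclic compounds. The electrocyclisation is assumed to show no useful facial bias, so half of the material is lost at the separation in step 6.

Step 1
Reactants: 1 squaric acid; 2 (−)-menthol
Product: 3 di-(−)-menthyl squarate
Conditions: 2 (2.2 equiv), toluene, reflux, Dean–Stark trap
Reagents that add atoms: none
Why: Azeotropic esterification of the vinylogous diacid is the usual way to dialkyl squarates, and the menthyl stereocentres come unchanged from the chiral pool.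

Step 2
Reactants: 3 di-(−)-menthyl squarate
Product: 5 3-[(−)-menthyloxy]-4-methylcyclobut-3-ene-1,2-dione, via methyl carbinol 4 (not isolated)
Conditions: MeLi, THF, −78 °C; then 2 M HCl, CH2Cl2, rt
Reagents that add atoms: methyllithium, [Li]C; water, O
Why: 1,2-Addition of an organolithium to a squarate carbonyl, followed by acid-induced loss of one alcohol, is the standard squarate to 3-alkoxy-4-alkylcyclobutenedione sequence, and the carbinol centre of 4 disappears again.

Step 3
Reactants: 6 2,2,6-trimethylcyclohexanone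
Product: 7 2,2,6-trimethylcyclohexanone hydrazone
Conditions: N2H4·H2O, Et3N, EtOH, reflux
Reagents that add atoms: hydrazine, NN
Why: This is a plain hydrazone condensation, slow at this hindered ketone but without a competing pathway.

Step 4
Reactants: 7 2,2,6-trimethylcyclohexanone hydrazone
Product: 8 2-iodo-1,3,3-trimethylcyclohex-1-ene
Conditions: I2, 1,1,3,3-tetramethylguanidine, Et2O, 0 °C to rt
Reagents that add atoms: iodine, II
Why: In this Barton vinyl iodide synthesis the only α-hydrogen sits on the methyl-bearing carbon, so one regioisomer can form and the stereocentre of 6 is erased.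

Step 5
Reactants: 8 2-iodo-1,3,3-trimethylcyclohex-1-ene; 5 3-[(−)-menthyloxy]-4-methylcyclobut-3-ene-1,2-dione
Product: 10 4-hydroxy-3-menthyloxy-2-methyl-4-(2,6,6-trimethylcyclohexenyl)cyclobutenone, via vinyllithium 9 (not isolated)
Conditions: 8, t-BuLi (2.0 equiv), Et2O, −78 °C; then 5, THF, −78 °C; aq. NH4Cl
Reagents that add atoms: none
Why: Iodine–lithium exchange is followed by 1,2-addition to the carbonyl next to the alkoxy-bearing carbon, because the other carbonyl is deactivated as a vinylogous ester; the new carbinol centre forms as a mixture and is erased in step 6.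

Step 6
Reactants: 10 4-hydroxy-3-menthyloxy-2-methyl-4-(2,6,6-trimethylcyclohexenyl)cyclobutenone
Product: 13 trans-fused 7-menthyloxy-6,9-enedione (4aS,8aS), via dienylketene 11 (not isolated), via dienol 12 (not isolated)
Conditions: p-xylene, 138 °C; then DBU (0.1 equiv), rt; separation of the C10 epimers on silica gel or by crystallisation
Reagents that add atoms: none
Why: Thermal conrotatory 4π opening of the C6–C9 bond of the cyclobutenone is torquoselective (the hydroxyl donor turns outward, the cyclohexenyl group inward) and gives the (Z)-dienylketene 11, whose ketene carbon C9 lies next to C10. Ring B then closes by a thermal disrotatory 6π electrocyclisation (C9–C10 bond) to dienol 12, and DBU tautomerises 12 to the enedione, so the four-membered ring C6–C7–C8–C9 has grown by C5 and C10. The closest known reaction type is the Moore rearrangement of 4-alkenyl-4-hydroxycyclobutenones; closure onto a fully substituted terminus is what dienylketenes do in the dark step of the Barton–Quinkert reaction, and because C10 carries no hydrogen the sequence ends at the enedione instead of a hydroquinone. C10 is not controlled by the substrate: both helical transition states are open, the two products are diastereomers only through the menthyl group, and the (10S) isomer is kept after separation. C5 is set by protonation of the planar dienol from the α face, opposite the C10 methyl and the axial C4 methyl, and the trans-fused diketone is also the isomer expected at equilibrium under DBU. The step needs ring closure to beat lactonisation of the ketene, which the outward-turning hydroxyl secures, and the regiochemistry (methyl next to C9, oxygen next to C6) was fixed in step 5.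

Step 7
Reactants: 13 trans-fused 7-menthyloxy-6,9-enedione
Product: 14 6β-hydroxy-7-menthyloxy-7-en-9-one
Conditions: NaBH4, CeCl3·7H2O, MeOH, −78 °C
Reagents that add atoms: none
Why: In this Luche reduction only the C6 carbonyl reacts, since C9 is a vinylogous ester next to quaternary C10, and hydride enters from the α face because the 10-methyl and axial 4-methyl block the β face, giving the 6β-alcohol and locking C5.

Step 8
Reactants: 15 (E)-3-methylpent-2-en-4-yn-1-ol
Product: 16 TBDPS ether of 15
Conditions: TBDPSCl, imidazole, DMF, rt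
Reagents that add atoms: tert-butyl(chloro)diphenylsilane, CC(C)(C)[Si](Cl)(c1ccccc1)c1ccccc1
Why: Standard silylation of a primary alcohol; TBDPS is chosen to survive the aqueous acid of step 11.

Step 9
Reactants: 16 TBDPS ether of 15
Product: 17 (E)-3-methylpenta-2,4-dienyl TBDPS ether
Conditions: H2 (1 atm), Pd/CaCO3 poisoned with Pb(OAc)2, quinoline, hexane, rt
Reagents that add atoms: none
Why: Lindlar-type semihydrogenation stops at the terminal vinyl group and leaves the E-trisubstituted double bond untouched.

Step 10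
Reactants: 17 (E)-3-methylpenta-2,4-dienyl TBDPS ether
Product: 19 (E)-5-iodo-3-methylpent-2-enyl TBDPS ether, via borane 18 (not isolated)
Conditions: 9-BBN, THF, 0 °C to rt; then I2, NaOMe, MeOH, 0 °C
Reagents that add atoms: iodine, II
Why: Anti-Markovnikov hydroboration by 9-BBN picks the monosubstituted double bond of the diene, and base-induced iodinolysis turns the primary B–C bond into the primary iodide.

Step 11
Reactants: 19 (E)-5-iodo-3-methylpent-2-enyl TBDPS ether; 14 6β-hydroxy-7-menthyloxy-7-en-9-one
Product: 22 15-TBDPSO-6β-hydroxylabda-8,13E-dien-7-one, via alkyllithium 20 (not isolated), via tertiary carbinol 21 (not isolated)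
Conditions: 19, t-BuLi (2.0 equiv), Et2O, −78 °C; 14, MeLi (1.0 equiv, takes up the OH proton), THF, −78 °C, then 20, −78 to 0 °C; 1 M HCl, THF, 0 °C
Reagents that add atoms: water, O
Why: In this Stork–Danheiser transposition the organolithium adds 1,2 to the non-enolisable C9 carbonyl anti to the 10-methyl, and mild acid ionises the tertiary allylic alcohol through the vinylogous oxocarbenium ion, releasing menthol and giving the C7 ketone with the tetrasubstituted C8=C9 double bond.

Step 12
Reactants: 22 15-TBDPSO-6β-hydroxylabda-8,13E-dien-7-one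
Product: 23 15-TBDPSO-labda-8,13E-diene-6β,7β-diol
Conditions: NaBH4, CeCl3·7H2O, MeOH, −40 to 0 °C
Reagents that add atoms: none
Why: Luche 1,2-reduction with axial attack from the α face, since the axial 6β-oxygen and the 10-methyl shield the β face, gives the 7β (pseudo-equatorial) alcohol.

Step 13
Reactants: 23 15-TBDPSO-labda-8,13E-diene-6β,7β-diol
Product: 24 7α-acetoxy-15-TBDPSO-labda-8,13E-dien-6β-ol
Conditions: PPh3, DIAD, AcOH, toluene, 0 °C to rt
Reagents that add atoms: acetic acid, CC(=O)O
Why: The Mitsunobu reaction activates only the allylic equatorial 7β-alcohol (the axial 6β-alcohol is flanked by the gem-dimethyl group), and acetate enters from the open α face with inversion; a competing allyl-cation pathway would also be captured axially from α, while SN2′ attack at fully substituted C9 is blocked.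

Step 14
Reactants: 24 7α-acetoxy-15-TBDPSO-labda-8,13E-dien-6β-ol
Product: 25 6β,7α-diacetoxy-15-TBDPSO-labda-8,13E-diene
Conditions: Ac2O, DMAP, pyridine, 40 °C
Reagents that add atoms: acetic anhydride, CC(=O)OC(C)=O
Why: DMAP-catalysed acetylation of the hindered axial alcohol; the trans-diaxial arrangement rules out acyl migration and no stereocentre is touched.

Step 15
Reactants: 25 6β,7α-diacetoxy-15-TBDPSO-labda-8,13E-diene
Product: 26 6β,7α-diacetoxylabda-8,13E-dien-15-ol
Conditions: HF·pyridine, pyridine, THF, 0 °C to rt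
Reagents that add atoms: none
Why: Buffered fluoride desilylation frees the primary allylic alcohol and leaves both secondary acetates in place.

Compound list
1 | squaric acid | O=C1C(O)=C(O)C1=O | starting material
2 | (−)-menthol, (1R,2S,5R) | CC(C)[C@@H]1CC[C@@H](C)C[C@H]1O | starting material
3 | di-(−)-menthyl squarate | O=C1C(=O)C(O[C@@H]2C[C@H](C)CC[C@H]2C(C)C)=C1O[C@@H]3C[C@H](C)CC[C@H]3C(C)C | intermediate
4 | 4-hydroxy-2,3-bis(menthyloxy)-4-methylcyclobut-2-en-1-one (both carbinol epimers, not isolated) | CC1(O)C(=O)C(O[C@@H]2C[C@H](C)CC[C@H]2C(C)C)=C1O[C@@H]3C[C@H](C)CC[C@H]3C(C)C | intermediate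
5 | 3-[(−)-menthyloxy]-4-methylcyclobut-3-ene-1,2-dione | CC1=C(O[C@@H]2C[C@H](C)CC[C@H]2C(C)C)C(=O)C1=O | intermediate
6 | 2,2,6-trimethylcyclohexanone (racemic, stereocentre lost in step 4) | CC1CCCC(C)(C)C1=O | starting material
7 | 2,2,6-trimethylcyclohexanone hydrazone | CC1CCCC(C)(C)C1=NN | intermediate
8 | 2-iodo-1,3,3-trimethylcyclohex-1-ene | CC1=C(I)C(C)(C)CCC1 | intermediate
9 | 2,6,6-trimethylcyclohex-1-enyllithium (not isolated) | CC1=C([Li])C(C)(C)CCC1 | intermediate
10 | 4-hydroxy-3-[(−)-menthyloxy]-2-methyl-4-(2,6,6-trimethylcyclohex-1-enyl)cyclobut-2-en-1-one (both carbinol epimers) | CC1=C(O[C@@H]2C[C@H](C)CC[C@H]2C(C)C)C(O)(C3=C(C)CCCC3(C)C)C1=O | intermediate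
11 | (Z)-dienylketene, C9 ketene carbon cis to the cyclohexenyl group (not isolated) | CC(=C=O)/C(O[C@@H]1C[C@H](C)CC[C@H]1C(C)C)=C(/O)C2=C(C)CCCC2(C)C | intermediate
12 | 6-hydroxy-7-menthyloxy-8-methyl-5,7-dien-9-one, 10β-CH3 (cyclohexa-2,4-dienone enol, not isolated) | OC=1C(O[C@@H]3C[C@H](C)CC[C@H]3C(C)C)=C(C)C(=O)[C@@]2(C)CCCC(C)(C)C=12 | intermediate
13 | (4aS,8aS)-3-[(−)-menthyloxy]-2,5,5,8a-tetramethyl-4a,5,6,7,8,8a-hexahydronaphthalene-1,4-dione; trans-fused, 5α-H, 10β-CH3, ketones at C6 and C9 | O=C1C(O[C@@H]3C[C@H](C)CC[C@H]3C(C)C)=C(C)C(=O)[C@@]2(C)CCCC(C)(C)[C@H]12 | intermediate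
14 | 6β-hydroxy derivative of 13 (6S; C9 vinylogous ester intact) | O[C@@H]1C(O[C@@H]3C[C@H](C)CC[C@H]3C(C)C)=C(C)C(=O)[C@@]2(C)CCCC(C)(C)[C@H]12 | intermediate
15 | (E)-3-methylpent-2-en-4-yn-1-ol | C#C/C(C)=C/CO | starting material
16 | (E)-3-methylpent-2-en-4-ynyl TBDPS ether | C#C/C(C)=C/CO[Si](c1ccccc1)(c1ccccc1)C(C)(C)C | intermediate
17 | (E)-3-methylpenta-2,4-dienyl TBDPS ether | C=C/C(C)=C/CO[Si](c1ccccc1)(c1ccccc1)C(C)(C)C | intermediate
18 | B-[(E)-3-methyl-5-(TBDPSO)pent-3-enyl]-9-BBN (not isolated) | B1(CC/C(C)=C/CO[Si](c2ccccc2)(c2ccccc2)C(C)(C)C)C3CCCC1CCC3 | intermediate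
19 | (E)-5-iodo-3-methylpent-2-enyl TBDPS ether | ICC/C(C)=C/CO[Si](c1ccccc1)(c1ccccc1)C(C)(C)C | intermediate
20 | (E)-3-methyl-5-(TBDPSO)pent-3-enyllithium (not isolated) | [Li]CC/C(C)=C/CO[Si](c1ccccc1)(c1ccccc1)C(C)(C)C | intermediate
21 | 6β,9β-dihydroxy-7-menthyloxy-7-ene with the side chain 9α (not isolated) | O[C@@H]1C(O[C@@H]3C[C@H](C)CC[C@H]3C(C)C)=C(C)[C@@](O)(CC/C(C)=C/CO[Si](c4ccccc4)(c4ccccc4)C(C)(C)C)[C@@]2(C)CCCC(C)(C)[C@H]12 | intermediate
22 | 15-(tert-butyldiphenylsilyloxy)-6β-hydroxylabda-8,13E-dien-7-one | O[C@@H]1C(=O)C(C)=C(CC/C(C)=C/CO[Si](c3ccccc3)(c3ccccc3)C(C)(C)C)[C@@]2(C)CCCC(C)(C)[C@H]12 | intermediate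
23 | 15-(tert-butyldiphenylsilyloxy)labda-8,13E-diene-6β,7β-diol | O[C@@H]1[C@H](O)C(C)=C(CC/C(C)=C/CO[Si](c3ccccc3)(c3ccccc3)C(C)(C)C)[C@@]2(C)CCCC(C)(C)[C@H]12 | intermediate
24 | 7α-acetoxy-15-(tert-butyldiphenylsilyloxy)labda-8,13E-dien-6β-ol | O[C@@H]1[C@@H](OC(C)=O)C(C)=C(CC/C(C)=C/CO[Si](c3ccccc3)(c3ccccc3)C(C)(C)C)[C@@]2(C)CCCC(C)(C)[C@H]12 | intermediate
25 | 6β,7α-diacetoxy-15-(tert-butyldiphenylsilyloxy)labda-8,13E-diene | CC(=O)O[C@@H]1[C@@H](OC(C)=O)C(C)=C(CC/C(C)=C/CO[Si](c3ccccc3)(c3ccccc3)C(C)(C)C)[C@@]2(C)CCCC(C)(C)[C@H]12 | intermediate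
26 | 6β,7α-diacetoxylabda-8,13E-dien-15-ol, (5S,6S,7S,10S) | CC(=O)O[C@@H]1[C@@H](OC(C)=O)C(C)=C(CC/C(C)=C/CO)[C@@]2(C)CCCC(C)(C)[C@H]12 | target

Total step count: 15. Longest linear sequence: 10 steps (3, 4, 5, 6, 7, 11, 12, 13, 14, 15). The squarate branch through steps 1 and 2 is equally long, and the side-chain branch (steps 8–10) is shorter.

Steps most likely to fail

Step 6. Inward rotation of the very bulky cyclohexenyl group may lose to inward rotation of the hydroxyl, which would drain the ketene by lactonisation, and closure onto the fully substituted terminus may be slow. The fallback sets out from 10 and comes back at 13.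
- The carbinol is capped (TMSOTf, 2,6-lutidine) as the trimethylsilyl ether F1.
- A silyl ether cannot add to the ketene, so an unproductive opening only reverts. Thermolysis should therefore funnel the material to the silyl dienol ether F2.
- K2CO3 in MeOH removes silicon with protonation at C5 and gives 13, which is separated as before.

Step 11. 1,2-Addition of a primary alkyllithium to a carbonyl flanked by quaternary C10 and the C8 methyl may be too slow, so that the reagent decays before it adds. The fallback sets out from 14 and comes back at 23.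
- A small sp2 nucleophile (vinylmagnesium bromide, CeCl3) is added to 14, and acid work-up gives the 9-vinyl hydroxy dienone F3.
- Luche reduction leads to the 9-vinyl 6β,7β-diol F4.
- Excess 9-BBN adds to the terminal CH2= to give the borane F5.
- A B-alkyl Suzuki–Miyaura coupling (PdCl2(dppf), Cs2CO3, aq. DMF) joins F5 with (E)-3-iodobut-2-enyl TBDPS ether F6, made from (E)-3-iodobut-2-en-1-ol and TBDPSCl. This completes the side chain and gives 23.

Step 13. Activation of the crowded allylic alcohol may end in elimination to the ring diene or in low conversion with the weak acid AcOH. The fallback sets out from 22 and comes back at 25.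
- C7 is set by hydroxyl-directed hydride delivery instead of inversion. Me4NBH(OAc)3 in MeCN/AcOH binds the axial 6β-hydroxyl and delivers hydride to the β face of the C7 ketone, giving the 6β,7α-diol F7.
- Ac2O, DMAP and pyridine convert F7 into 25.

Further compounds
F1 | step 6 | trimethylsilyl ether of 10 | CC1=C(O[C@@H]2C[C@H](C)CC[C@H]2C(C)C)C(O[Si](C)(C)C)(C3=C(C)CCCC3(C)C)C1=O
F2 | step 6 | 6-trimethylsilyloxy-7-menthyloxy-8-methyl-5,7-dien-9-one, 10β-CH3 | C[Si](C)(C)OC=1C(O[C@@H]3C[C@H](C)CC[C@H]3C(C)C)=C(C)C(=O)[C@@]2(C)CCCC(C)(C)C=12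
F3 | step 11 | 6β-hydroxy-9-vinyl-8-en-7-one (bicyclic core, 5α-H, 10β-CH3) | O[C@@H]1C(=O)C(C)=C(C=C)[C@@]2(C)CCCC(C)(C)[C@H]12
F4 | step 11 | 9-vinyl-8-ene-6β,7β-diol | O[C@@H]1[C@H](O)C(C)=C(C=C)[C@@]2(C)CCCC(C)(C)[C@H]12
F5 | step 11 | B-alkyl-9-BBN from F4 (boron on C12, hydroxyls drawn free) | O[C@@H]1[C@H](O)C(C)=C(CCB3C4CCCC3CCC4)[C@@]2(C)CCCC(C)(C)[C@H]12
F6 | step 11 | (E)-3-iodobut-2-enyl TBDPS ether | I/C(C)=C/CO[Si](c1ccccc1)(c1ccccc1)C(C)(C)C
F7 | step 13 | 15-(tert-butyldiphenylsilyloxy)labda-8,13E-diene-6β,7α-diol | O[C@@H]1[C@@H](O)C(C)=C(CC/C(C)=C/CO[Si](c3ccccc3)(c3ccccc3)C(C)(C)C)[C@@]2(C)CCCC(C)(C)[C@H]12
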